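## Retrosynthetic overview

1. The (E)-styrene C=C is cut (Horner–Wadsworth–Emmons) into the α-quaternary aldehyde 10 and the C8-benzylic phosphonate 17 of 7-methoxycoumarin (fragment B).
2. The cyclohexene ring and both stereocentres of 10 come from one enantioselective, amine-catalysed Diels–Alder reaction of coumarin diene 8 (fragment A) with methacrolein 9.
3. Diene 8 comes from suberenol 6, which comes from a Heck reaction of 6-bromo-7-methoxycoumarin 4 with 2-methylbut-3-en-2-ol 5.
4. Ring order: the two coumarin pyranone rings first (Wittig–lactonisation of salicylaldehydes 1 and 11), then the cyclohexene ring in step 4; the final olefination forms no ring.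

Assumption: salicylaldehydes 1 and 11 are taken as catalogue compounds, and because no precedent fixes the facial sense of the new step 4, the pseudo-enantiomer of the cinchona amine is chosen, after a first run, so that the (1R,2R) adduct is formed.

## Route

Step 1
Reactants: 1 5-bromo-2-hydroxy-4-methoxybenzaldehyde
Product: 4 6-bromo-7-methoxycoumarin, via E-cinnamate ester 2 (not isolated), via Z-cinnamate ester 3 (not isolated)
Conditions: Ph3P=CHCO2Et (1.2 equiv), PhNEt2, 210 °C, 3 h
Reagents that add atoms: ethyl (triphenylphosphoranylidene)acetate, CCOC(=O)C=P(c1ccccc1)(c1ccccc1)c1ccccc1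
Why: Wittig olefination of the salicylaldehyde gives the cinnamates, and at 210 °C the E-ester isomerises to the Z-ester, whose phenol lactonises with loss of ethanol (Wittig–lactonisation coumarin synthesis); no stereocentre is formed.

Step 2
Reactants: 4 6-bromo-7-methoxycoumarin; 5 2-methylbut-3-en-2-ol
Product: 6 suberenol (6-[(E)-3-hydroxy-3-methylbut-1-enyl]-7-methoxycoumarin)
Conditions: Pd(OAc)2 (5 mol%), P(o-tol)3 (10 mol%), Et3N (2 equiv), DMF, 100 °C
Reagents that add atoms: none
Why: Mizoroki–Heck reaction, in which insertion of the terminal alkene and syn-β-hydride elimination from the benzylic carbon (the carbinol carbon has no hydrogen) give only the E-styrenyl alcohol, while the lactone and the coumarin C3=C4 bond stay inert.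

Step 3
Reactants: 6 suberenol
Product: 8 7-methoxy-6-[(E)-3-methylbuta-1,3-dienyl]coumarin, via tertiary allylic mesylate 7 (not isolated)
Conditions: MsCl (1.5 equiv), Et3N (4 equiv), CH2Cl2, 0 °C → rt; product kept cold, in solution, with a trace of BHT, and used at once
Reagents that add atoms: none
Why: Dehydration by mesylation–elimination, in which the tertiary mesylate ionises to the aryl-stabilised allyl cation and loses a methyl proton to Et3N; the only β-hydrogens are on the two methyl groups, so a single E-1,3-diene forms.

Step 4
Reactants: 8 7-methoxy-6-[(E)-3-methylbuta-1,3-dienyl]coumarin; 9 methacrolein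
Product: 10 (1R,2R)-2-(7-methoxy-2-oxo-2H-chromen-6-yl)-1,4-dimethylcyclohex-3-ene-1-carbaldehyde (coumarinyl and formyl groups cis)
Conditions: 9-amino(9-deoxy)epi-quinine or 9-amino(9-deoxy)epi-quinidine (20 mol%, pseudo-enantiomer as required for (1R,2R)-10), CF3CO2H (40 mol%), toluene, 0 °C → 23 °C, 48–72 h, dark; dienophile in fourfold excess, the surplus removed by evaporation
Reagents that add atoms: none
Why: Proposed new method: the primary amine condenses with the α-branched enal 9 (where secondary amines fail for steric reasons) to an N–H iminium trifluoroacetate whose lowered LUMO is attacked by the electron-rich 1-aryl-3-methyl diene 8 in a strongly asynchronous, ortho/para-regioselective [4+2] cycloaddition (diene CH2 terminus to the iminium β-CH2 first, then ArCH to Cα) through the transition state with the C=N+ group endo, which puts the coumarinyl group cis to the formyl group, while the protonated quinuclidine–counter-anion array and the quinoline wall of the catalyst are meant to leave only the Cα Si face open, so both stereocentres (1R,2R) are set in this one atom-economical step from achiral partners and the water formed in the condensation returns the amine by hydrolysis of the product iminium; the closest known reaction type is the primary-ammonium (iminium) catalysed Diels–Alder reaction of α-substituted acroleins with cyclopentadiene and simple dienes, together with cinchona primary-amine iminium activation of α-branched enals, neither of which has been shown for methacrolein with an acyclic 1-aryl diene.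

Step 5
Reactants: 11 2-hydroxy-4-methoxy-3-methylbenzaldehyde
Product: 14 7-methoxy-8-methylcoumarin, via E-cinnamate ester 12 (not isolated), via Z-cinnamate ester 13 (not isolated)
Conditions: Ph3P=CHCO2Et (1.2 equiv), PhNEt2, 210 °C, 3 h
Reagents that add atoms: ethyl (triphenylphosphoranylidene)acetate, CCOC(=O)C=P(c1ccccc1)(c1ccccc1)c1ccccc1
Why: Same Wittig–lactonisation coumarin synthesis as in step 1 (olefination, thermal E-to-Z isomerisation, lactonisation with loss of ethanol).

Step 6
Reactants: 14 7-methoxy-8-methylcoumarin
Product: 15 8-(bromomethyl)-7-methoxycoumarin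
Conditions: NBS (1.05 equiv), AIBN (5 mol%), PhCF3, 85 °C
Reagents that add atoms: N-bromosuccinimide, O=C1CCC(=O)N1Br
Why: Wohl–Ziegler radical bromination, in which the radical chain abstracts a benzylic hydrogen of the C8 methyl group and the non-polar medium with AIBN suppresses ionic bromination at C3 or C6.

Step 7
Reactants: 15 8-(bromomethyl)-7-methoxycoumarin
Product: 17 diethyl [(7-methoxy-2-oxo-2H-chromen-8-yl)methyl]phosphonate, via triethoxyphosphonium bromide 16 (not isolated)
Conditions: P(OEt)3 (5 equiv, neat), 130 °C, 3 h, EtBr distilled off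
Reagents that add atoms: triethyl phosphite, CCOP(OCC)OCC
Why: Michaelis–Arbuzov reaction, in which SN2 attack of the phosphite on the benzylic bromide and dealkylation of the phosphonium salt by bromide give the phosphonate.

Step 8
Reactants: 17 diethyl [(7-methoxy-2-oxo-2H-chromen-8-yl)methyl]phosphonate; 10 (1R,2R)-2-(7-methoxy-2-oxo-2H-chromen-6-yl)-1,4-dimethylcyclohex-3-ene-1-carbaldehyde
Product: 19 7-methoxy-6-[(1S,6S)-6-[(E)-2-(7-methoxy-2-oxo-2H-chromen-8-yl)ethenyl]-3,6-dimethylcyclohex-2-en-1-yl]-2H-chromen-2-one, via sodium phosphonate carbanion 18 (not isolated)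
Conditions: NaH (1.2 equiv), THF–DMF 5:1, 0 °C, 30 min; then the aldehyde added, 0 °C → rt; phosphonate in 1.3-fold excess
Reagents that add atoms: none
Why: Horner–Wadsworth–Emmons olefination, in which the benzylic phosphonate carbanion adds reversibly to the non-enolisable aldehyde and eliminates diethyl phosphate from the more stable adduct to give the E-alkene; neither stereocentre is touched, and both descriptors change from R to S only because the CIP priorities change.

## Compound list

1 | 5-bromo-2-hydroxy-4-methoxybenzaldehyde | COc1cc(O)c(C=O)cc1Br | starting material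
2 | ethyl (E)-3-(5-bromo-2-hydroxy-4-methoxyphenyl)prop-2-enoate | CCOC(=O)/C=C/c1cc(Br)c(OC)cc1O | intermediate (not isolated)
3 | ethyl (Z)-3-(5-bromo-2-hydroxy-4-methoxyphenyl)prop-2-enoate | CCOC(=O)/C=C\c1cc(Br)c(OC)cc1O | intermediate (not isolated)
4 | 6-bromo-7-methoxy-2H-chromen-2-one (6-bromo-7-methoxycoumarin) | COc1cc2oc(=O)ccc2cc1Br | intermediate
5 | 2-methylbut-3-en-2-ol | CC(C)(O)C=C | starting material
6 | suberenol (6-[(E)-3-hydroxy-3-methylbut-1-enyl]-7-methoxy-2H-chromen-2-one) | COc1cc2oc(=O)ccc2cc1/C=C/C(C)(C)O | intermediate
7 | (E)-4-(7-methoxy-2-oxo-2H-chromen-6-yl)-2-methylbut-3-en-2-yl methanesulfonate | COc1cc2oc(=O)ccc2cc1/C=C/C(C)(C)OS(C)(=O)=O | intermediate (not isolated)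
8 | 7-methoxy-6-[(E)-3-methylbuta-1,3-dienyl]-2H-chromen-2-one | COc1cc2oc(=O)ccc2cc1/C=C/C(C)=C | intermediate
9 | methacrolein (2-methylprop-2-enal) | CC(=C)C=O | starting material
10 | (1R,2R)-2-(7-methoxy-2-oxo-2H-chromen-6-yl)-1,4-dimethylcyclohex-3-ene-1-carbaldehyde | COc1cc2oc(=O)ccc2cc1[C@H]1C=C(C)CC[C@@]1(C)C=O | intermediate
11 | 2-hydroxy-4-methoxy-3-methylbenzaldehyde | COc1ccc(C=O)c(O)c1C | starting material
12 | ethyl (E)-3-(2-hydroxy-4-methoxy-3-methylphenyl)prop-2-enoate | CCOC(=O)/C=C/c1ccc(OC)c(C)c1O | intermediate (not isolated)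
13 | ethyl (Z)-3-(2-hydroxy-4-methoxy-3-methylphenyl)prop-2-enoate | CCOC(=O)/C=C\c1ccc(OC)c(C)c1O | intermediate (not isolated)
14 | 7-methoxy-8-methyl-2H-chromen-2-one | COc1ccc2ccc(=O)oc2c1C | intermediate
15 | 8-(bromomethyl)-7-methoxy-2H-chromen-2-one | COc1ccc2ccc(=O)oc2c1CBr | intermediate
16 | triethoxy[(7-methoxy-2-oxo-2H-chromen-8-yl)methyl]phosphonium bromide | CCO[P+](OCC)(OCC)Cc1c(OC)ccc2ccc(=O)oc12.[Br-] | intermediate (not isolated)
17 | diethyl [(7-methoxy-2-oxo-2H-chromen-8-yl)methyl]phosphonate | CCOP(=O)(OCC)Cc1c(OC)ccc2ccc(=O)oc12 | intermediate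
18 | sodium salt of the benzylic carbanion of 17 | CCOP(=O)(OCC)[CH-]c1c(OC)ccc2ccc(=O)oc12.[Na+] | intermediate (not isolated)
19 | 7-methoxy-6-[(1S,6S)-6-[(E)-2-(7-methoxy-2-oxo-2H-chromen-8-yl)ethenyl]-3,6-dimethylcyclohex-2-en-1-yl]-2H-chromen-2-one | COc1cc2oc(=O)ccc2cc1[C@H]1C=C(C)CC[C@@]1(C)/C=C/c1c(OC)ccc2ccc(=O)oc12 | target

## Step count and risks

Total steps: 8. Longest linear sequence: 5 (steps 1, 2, 3, 4, 8); fragment B (steps 5–7) is made in parallel.

**Step 4 (the new cycloaddition).** The iminium of methacrolein may be too weak a dienophile for 8, diene 8 may self-dimerise, and the cis/trans ratio or ee may be low because ring closure can become stepwise through the aryl-stabilised allyl cation. The ee is read by chiral HPLC on 10 and raised by recrystallisation of 10 or 19 if needed. The fallback uses known chemistry; it sets out from 8 (with 9) and comes back at 10. The amine catalyst is replaced by a chiral boron Lewis acid: the o-tolyl oxazaborolidine from diphenylprolinol, protonated with Tf2NH (20 mol%), in CH2Cl2 at −78 → −40 °C. Oxazaborolidinium-catalysed Diels–Alder reactions of 2-methylacrolein with dienes are established, and with an acyclic 1-substituted diene the endo (cis) adduct with the quaternary formyl centre is expected. The catalyst antipode is the one that opens the Cα Si face of the boron-bound enal by the formyl C–H···O model. It stays metal-free and makes no new compound.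

**Step 6 (benzylic bromination).** The methoxy-activated coumarin can be brominated in the ring (C3 or C6) or twice at the methyl group. The fallback drops the C8 benzylic arm altogether and makes the styrene bond at the aryl–vinyl position; it sets out from 10 and comes back at 19. Aldehyde 10 is methylenated (Ph3PCH3Br, KOtBu, THF, 0 °C) to 6-[(1S,6S)-6-ethenyl-3,6-dimethylcyclohex-2-en-1-yl]-7-methoxycoumarin F1. Bought 7-hydroxycoumarin is iodinated at C8 (I2, KI, aqueous NH3, rt) to 7-hydroxy-8-iodocoumarin F2 and O-methylated (MeI, K2CO3, acetone) to 8-iodo-7-methoxycoumarin F3. A Heck reaction of F1 with F3 (Pd(OAc)2, Bu4NCl, NaHCO3, DMF, 90 °C) gives 19 as the E-isomer, because the vinyl group on the quaternary carbon can only eliminate toward the aryl side.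

**Step 8 (olefination).** The aldehyde is neopentyl-like and hindered, and the carbanion or base can attack a coumarin lactone (conjugate addition or ring opening). The fallback replaces the basic olefination by a neutral organozinc addition followed by elimination; it sets out from 10 and 15 and comes back at 19. Zinc insertion into 15 (Zn dust, LiCl, THF, rt) gives (7-methoxy-2-oxo-2H-chromen-8-yl)methylzinc bromide F4. This adds to 10 (MgCl2, THF, 0 °C → rt) to give the secondary alcohol 8-[2-hydroxy-2-(cyclohexenyl)ethyl]-7-methoxycoumarin F5 (ring stereocentres as in 10, both carbinol epimers). Mesylation (MsCl, Et3N, CH2Cl2, 0 °C) gives the mesylate F6. E2 elimination with DBU in toluene at 90 °C can only remove a benzylic hydrogen, since the other neighbour is quaternary, and gives the conjugated E-alkene 19.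

## Further compounds

F0 | step 4 | none | none
F1 | step 6 | 6-[(1S,6S)-6-ethenyl-3,6-dimethylcyclohex-2-en-1-yl]-7-methoxy-2H-chromen-2-one | COc1cc2oc(=O)ccc2cc1[C@H]1C=C(C)CC[C@@]1(C)C=C
F2 | step 6 | 7-hydroxy-8-iodo-2H-chromen-2-one | Oc1ccc2ccc(=O)oc2c1I
F3 | step 6 | 8-iodo-7-methoxy-2H-chromen-2-one | COc1ccc2ccc(=O)oc2c1I
F4 | step 8 | (7-methoxy-2-oxo-2H-chromen-8-yl)methylzinc bromide | COc1ccc2ccc(=O)oc2c1C[Zn]Br
F5 | step 8 | secondary alcohol from addition of F4 to the formyl group of 10 (ring stereocentres as in 10, carbinol centre both epimers) | COc1cc2oc(=O)ccc2cc1[C@H]1C=C(C)CC[C@@]1(C)C(O)Cc1c(OC)ccc2ccc(=O)oc12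
F6 | step 8 | methanesulfonate of F5 | COc1cc2oc(=O)ccc2cc1[C@H]1C=C(C)CC[C@@]1(C)C(OS(C)(=O)=O)Cc1c(OC)ccc2ccc(=O)oc12
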